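**Retrosynthetic overview**
1. Target 19 ⇒ global desilylation of hexasilyl adduct 18, under non-basic conditions so the flavanone centre is not racemised.
2. Cyclohexene ring (formed last; sets C3''/C4''/C5'', all-trans) ⇒ exo Diels–Alder of 2'-hydroxychalcone 17 with flavanone-diene 11, mediated by a chiral boron complex.
3. Diene 11 ⇒ Stille coupling of bromoflavanone 7 with dienylstannane 10.
4. Flavanone C2–C1' bond and the 2R centre ⇒ proposed enantioselective decarboxylative Friedel–Crafts addition of 4-bromoresorcinol (5) to chromone-3-carboxylic acid 4. The pyranone ring is made first, by Vilsmeier cyclisation of resacetophenone (1).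
5. Chalcone 17 ⇒ Claisen–Schmidt condensation of MOM-protected 1 and 2,4-dihydroxybenzaldehyde (13), then a MOM-to-TBS switch.

Assumption: the target is taken exactly as drawn, i.e. all-trans cyclohexene (3''R,4''R,5''S; C1 R, C5 S, C6 R in cyclohex-2-enyl numbering) and 2R flavanone. Catalysts and protecting-group reagents are not numbered; they are given by name and SMILES in each step.

**Route**

Step 1
Reactants: 1, 1-(2,4-dihydroxyphenyl)ethanone
Product: 2, 7-hydroxy-4-oxo-4H-chromene-3-carbaldehyde
Conditions: POCl3, DMF, 0 → 50 °C; then ice/H2O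
Reagents that add atoms: DMF, CN(C)C=O (supplies C2 and the formyl carbon); water, O (formyl oxygen)
Why: Vilsmeier–Haack double formylation of the acetyl CH3, cyclisation of the ortho phenol onto the iminium and hydrolysis give the 3-formylchromone; any 7-O-formate is hydrolysed on work-up.

Step 2
Reactants: 2
Product: 3, 4-oxo-7-(triisopropylsilyloxy)-4H-chromene-3-carbaldehyde
Conditions: TIPSOTf, 2,6-lutidine, CH2Cl2, 0 °C
Reagents that add atoms: TIPSOTf, CC(C)[Si](C(C)C)(C(C)C)OS(=O)(=O)C(F)(F)F
Why: O-silylation of the acidic 7-OH with a non-nucleophilic base, so nothing adds to the electrophilic C2; bulky TIPS is chosen to survive steps 3 and 4.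

Step 3
Reactants: 3
Product: 4, 4-oxo-7-(triisopropylsilyloxy)-4H-chromene-3-carboxylic acid
Conditions: NaClO2, NaH2PO4, 2-methyl-2-butene, t-BuOH/THF/H2O, 0 °C → rt
Reagents that add atoms: sodium chlorite, [Na+].[O-]Cl=O
Why: Pinnick oxidation converts the aldehyde to the acid without touching the chromone enone or the aryl silyl ether.

Step 4 (proposed new transformation)
Reactants: 4; 5, 4-bromobenzene-1,3-diol (2 equiv)
Product: 6, (2R)-2-(5-bromo-2,4-dihydroxyphenyl)-7-(triisopropylsilyloxy)chroman-4-one
Conditions: 9-amino-9-deoxy-epi-quinidine or -epi-quinine 3,5-(CF3)2C6H3-squaramide (10 mol%; whichever gives (2R)-6), PhMe/CH2Cl2 1:1, 4 Å MS, −20 °C → rt, then 35 °C (–CO2); one recrystallisation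
Reagents that add atoms: none (CO2 is lost)
Why: Proposed new method: a catalytic enantioselective decarboxylative Friedel–Crafts conjugate addition of a resorcinol C–H to a chromone-3-carboxylic acid. The quinuclidine forms a chiral ammonium carboxylate with 4 while the squaramide N–H bonds hold the C4=O/carboxylate. The 1-OH of 5 is hydrogen-bonded to this assembly, so C6 (ortho to that OH, para to the other) attacks C2 of the doubly activated chromone on one face. Re-aromatisation and irreversible loss of CO2 from the β-keto acid then give the flavanone, forming the C2–C1' bond and setting C2 as R under catalyst control. Competing O-addition is reversible and drains to the C-adduct. The two pseudo-enantiomeric catalysts give opposite enantiomers; the 2R configuration is confirmed by CD on 6. Closest known reactions: cinchona-squaramide-catalysed ortho-Friedel–Crafts alkylations of naphthols and electron-rich phenols with Michael acceptors, and amine-catalysed decarboxylative Michael additions of carbon acids to chromone-3-carboxylic acids.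

Step 5
Reactants: 6
Product: 7, (2R)-2-[5-bromo-2,4-bis(tert-butyldimethylsilyloxy)phenyl]-7-(triisopropylsilyloxy)chroman-4-one
Conditions: TBSCl, imidazole, CH2Cl2, 0 °C
Reagents that add atoms: TBSCl, CC(C)(C)[Si](C)(C)Cl
Why: Phenol silylation with a weak base at 0 °C is too mild for E1cB opening of the flavanone, so C2 is retained; capping the 2'/4'-OH also shuts down the quinone-methide racemisation pathway.

Step 6
Reactants: 8, 2-methylbut-1-en-3-yne; 9, tributyltin hydride
Product: 10, tributyl[(1E)-3-methylbuta-1,3-dien-1-yl]stannane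
Conditions: AIBN (cat.), neat, sealed tube, 85 °C; distil
Reagents that add atoms: none beyond reactant 9
Why: Radical hydrostannylation of the terminal alkyne puts tin on the terminal carbon and equilibrates to the thermodynamic E-dienylstannane.

Step 7
Reactants: 7; 10
Product: 11, (2R)-2-{2,4-bis(tert-butyldimethylsilyloxy)-5-[(1E)-3-methylbuta-1,3-dien-1-yl]phenyl}-7-(triisopropylsilyloxy)chroman-4-one
Conditions: Pd(P(t-Bu)3)2 (5 mol%), CuI (10 mol%), PhMe, 80 °C (no base, no fluoride)
Reagents that add atoms: none beyond reactant 10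
Why: Stille coupling transfers the dienyl group with retention of E geometry under neutral conditions, so neither the silyl ethers nor the base-labile flavanone centre is touched.

Step 8
Reactants: 1
Product: 12, 1-[2-hydroxy-4-(methoxymethoxy)phenyl]ethanone
Conditions: MOMCl (1.1 equiv), K2CO3, acetone, rt
Reagents that add atoms: MOMCl, COCCl
Why: Williamson-type alkylation is selective for the free 4-OH because the 2-OH is hydrogen-bonded to the carbonyl.

Step 9
Reactants: 13, 2,4-dihydroxybenzaldehyde
Product: 14, 2,4-bis(methoxymethoxy)benzaldehyde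
Conditions: NaH, MOMCl (2.5 equiv), DMF, 0 °C → rt
Reagents that add atoms: MOMCl, COCCl
Why: Full deprotonation alkylates both phenols, giving an aldehyde that survives hydroxide in the aldol step.

Step 10
Reactants: 12; 14
Product: 15, (E)-3-[2,4-bis(methoxymethoxy)phenyl]-1-[2-hydroxy-4-(methoxymethoxy)phenyl]prop-2-en-1-one
Conditions: KOH, EtOH/H2O, rt
Reagents that add atoms: none
Why: Claisen–Schmidt aldol condensation with E1cB dehydration gives the thermodynamic E-chalcone; MOM ethers are stable to hydroxide.

Step 11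
Reactants: 15
Product: 16, (E)-1,3-bis(2,4-dihydroxyphenyl)prop-2-en-1-one
Conditions: 3 M HCl, MeOH, 60 °C, short reaction time
Reagents that add atoms: none
Why: Acid-catalysed acetal cleavage removes the three MOM groups; brief heating limits chalcone-to-flavanone or flavylium isomerisation of this known chalcone.

Step 12
Reactants: 16
Product: 17, (E)-3-[2,4-bis(tert-butyldimethylsilyloxy)phenyl]-1-[4-(tert-butyldimethylsilyloxy)-2-hydroxyphenyl]prop-2-en-1-one
Conditions: TBSCl (3.2 equiv), imidazole, DMF, 0 °C
Reagents that add atoms: TBSCl, CC(C)(C)[Si](C)(C)Cl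
Why: The three unchelated phenols silylate much faster than the 2'-OH, which is hydrogen-bonded to the ketone, leaving exactly the OH needed for boron chelation.

Step 13
Reactants: 11 (1.0 equiv); 17 (1.5 equiv)
Product: 18, (2R)-2-{2,4-bis(tert-butyldimethylsilyloxy)-5-[(1R,5S,6R)-5-[2,4-bis(tert-butyldimethylsilyloxy)phenyl]-6-[4-(tert-butyldimethylsilyloxy)-2-hydroxybenzoyl]-3-methylcyclohex-2-en-1-yl]phenyl}-7-(triisopropylsilyloxy)chroman-4-one (exo, all-trans adduct)
Conditions: VANOL/BH3·THF/AcOH (1:1:1, 1.5 equiv, preformed in THF, volatiles removed), using the VANOL enantiomer that gives the 3''R,4''R,5''S adduct; 17, then 11, PhCF3, rt → 40 °C; exo isomer separated from endo by chromatography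
Reagents that add atoms: none
Why: Chiral-boron-mediated Diels–Alder of a 2'-hydroxychalcone: the 2'-O–B/C=O chelate locks and activates the s-cis enone, and the ligand shields one face so the diene adds to the Cα-Si/Cβ-Si face. The "ortho/para" regiochemistry bonds the aryl-bearing diene carbon to Cα. E-chalcone geometry gives 4'',5''-trans and the exo transition state gives 3'',4''-trans, i.e. 3''R,4''R,5''S. This reagent class typically gives exo and endo adducts in comparable amounts, each in high ee. The ligand enantiomer is chosen for the 4''R,5''S series, and the first batch is checked by CD.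

Step 14
Reactants: 18
Product: 19, (2R)-2-{5-[(1R,5S,6R)-6-(2,4-dihydroxybenzoyl)-5-(2,4-dihydroxyphenyl)-3-methylcyclohex-2-en-1-yl]-2,4-dihydroxyphenyl}-7-hydroxychroman-4-one (target, CID 11157778)
Conditions: HF·pyridine, pyridine, THF, 0 °C → rt; pH 6 buffer work-up
Reagents that add atoms: none
Why: Fluoride cleavage of all six aryl silyl ethers in a buffered, non-basic medium avoids retro-oxa-Michael racemisation of the flavanone, C4'' epimerisation and strong-acid ketalisation; no stereocentre is touched.

**Compound list**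
1 | 1-(2,4-dihydroxyphenyl)ethanone | CC(=O)c1ccc(O)cc1O | starting material
2 | 7-hydroxy-4-oxo-4H-chromene-3-carbaldehyde | O=Cc1coc2cc(O)ccc2c1=O | intermediate
3 | 4-oxo-7-(triisopropylsilyloxy)-4H-chromene-3-carbaldehyde | O=Cc1coc2cc(O[Si](C(C)C)(C(C)C)C(C)C)ccc2c1=O | intermediate
4 | 4-oxo-7-(triisopropylsilyloxy)-4H-chromene-3-carboxylic acid | OC(=O)c1coc2cc(O[Si](C(C)C)(C(C)C)C(C)C)ccc2c1=O | intermediate
5 | 4-bromobenzene-1,3-diol | Oc1ccc(Br)c(O)c1 | starting material
6 | (2R)-2-(5-bromo-2,4-dihydroxyphenyl)-7-(triisopropylsilyloxy)chroman-4-one | Oc1cc(O)c(Br)cc1[C@H]1CC(=O)c2ccc(O[Si](C(C)C)(C(C)C)C(C)C)cc2O1 | intermediate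
7 | (2R)-2-[5-bromo-2,4-bis(TBS-oxy)phenyl]-7-(TIPS-oxy)chroman-4-one | CC(C)(C)[Si](C)(C)Oc1cc(O[Si](C)(C)C(C)(C)C)c(Br)cc1[C@H]1CC(=O)c2ccc(O[Si](C(C)C)(C(C)C)C(C)C)cc2O1 | intermediate
8 | 2-methylbut-1-en-3-yne | C=C(C)C#C | starting material
9 | tributyltin hydride | CCCC[SnH](CCCC)CCCC | starting material
10 | tributyl[(1E)-3-methylbuta-1,3-dien-1-yl]stannane | C=C(C)/C=C/[Sn](CCCC)(CCCC)CCCC | intermediate
11 | (2R)-2-{2,4-bis(TBS-oxy)-5-[(1E)-3-methylbuta-1,3-dien-1-yl]phenyl}-7-(TIPS-oxy)chroman-4-one | C=C(C)/C=C/c1cc([C@H]2CC(=O)c3ccc(O[Si](C(C)C)(C(C)C)C(C)C)cc3O2)c(O[Si](C)(C)C(C)(C)C)cc1O[Si](C)(C)C(C)(C)C | intermediate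
12 | 1-[2-hydroxy-4-(methoxymethoxy)phenyl]ethanone | CC(=O)c1ccc(OCOC)cc1O | intermediate
13 | 2,4-dihydroxybenzaldehyde | O=Cc1ccc(O)cc1O | starting material
14 | 2,4-bis(methoxymethoxy)benzaldehyde | O=Cc1ccc(OCOC)cc1OCOC | intermediate
15 | (E)-3-[2,4-bis(methoxymethoxy)phenyl]-1-[2-hydroxy-4-(methoxymethoxy)phenyl]prop-2-en-1-one | COCOc1ccc(/C=C/C(=O)c2ccc(OCOC)cc2O)c(OCOC)c1 | intermediate
16 | (E)-1,3-bis(2,4-dihydroxyphenyl)prop-2-en-1-one | O=C(/C=C/c1ccc(O)cc1O)c1ccc(O)cc1O | intermediate
17 | (E)-3-[2,4-bis(TBS-oxy)phenyl]-1-[4-(TBS-oxy)-2-hydroxyphenyl]prop-2-en-1-one | O=C(/C=C/c1ccc(O[Si](C)(C)C(C)(C)C)cc1O[Si](C)(C)C(C)(C)C)c1ccc(O[Si](C)(C)C(C)(C)C)cc1O | intermediate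
18 | hexasilyl exo adduct (name in step 13) | CC1=C[C@@H](c2cc([C@H]3CC(=O)c4ccc(O[Si](C(C)C)(C(C)C)C(C)C)cc4O3)c(O[Si](C)(C)C(C)(C)C)cc2O[Si](C)(C)C(C)(C)C)[C@H](C(=O)c2ccc(O[Si](C)(C)C(C)(C)C)cc2O)[C@@H](c2ccc(O[Si](C)(C)C(C)(C)C)cc2O[Si](C)(C)C(C)(C)C)C1 | intermediate
19 | (2R)-2-{5-[(1R,5S,6R)-6-(2,4-dihydroxybenzoyl)-5-(2,4-dihydroxyphenyl)-3-methylcyclohex-2-en-1-yl]-2,4-dihydroxyphenyl}-7-hydroxychroman-4-one | CC1=C[C@@H](c2cc([C@H]3CC(=O)c4ccc(O)cc4O3)c(O)cc2O)[C@H](C(=O)c2ccc(O)cc2O)[C@@H](c2ccc(O)cc2O)C1 | target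

**Totals**
Total steps: 14.
Longest linear sequence: 8 steps (1 → 2 → 3 → 4 → 6 → 7 → 11 → 18 → 19, i.e. steps 1, 2, 3, 4, 5, 7, 13, 14).

**Three steps most likely to fail**
- **Step 4 (proposed new Friedel–Crafts flavanone synthesis).** Risks are low reactivity of the bromoresorcinol, modest ee, and amine-induced racemisation of the product. Fallback (known chemistry, forms the C2–O bond instead of C2–C1'): Knoevenagel condensation of 5-bromo-2,4-bis(TIPS-oxy)benzaldehyde (from commercial 5-bromo-2,4-dihydroxybenzaldehyde) with tert-butyl 3-[2-hydroxy-4-(TIPS-oxy)phenyl]-3-oxopropanoate, then cinchona-thiourea-catalysed enantioselective intramolecular oxa-Michael cyclisation and TsOH-mediated loss of the tert-butyl ester. This gives the all-TIPS analogue of 7, which enters step 7 unchanged.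
- **Step 13 (Diels–Alder).** Risks are a poor exo:endo ratio and the untested silyl-ether substrates. Fallback: a biocatalytic cycloaddition using an exo-selective FAD-dependent Morus Diels–Alderase on desilylated 11 and free chalcone 16 in buffer. This enzyme class gives all-trans 3''R,4''R,5''S adducts from unprotected 2'-hydroxychalcones and dehydroprenyl aryl dienes, and would deliver 19 directly.
- **Step 7 (Stille coupling on a hindered, electron-rich aryl bromide).** Risks are slow oxidative addition and diene oligomerisation. Fallback: build the diene in two steps by Heck coupling of 7 with 2-methylbut-3-en-2-ol (Pd/P(t-Bu)3, Cy2NMe, rt) to the E-allylic tertiary alcohol, then Burgess dehydration to 11.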